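The delta run crawls at first, with 0.044 M of target at 25 min, and then takes off, so we read it as two channels: a catalyst channel that needs no target, and a channel fed by the target already made (autocatalysis).

| flask | starting material | free catalyst | time |
|---|---|---|---|
| delta | 0.800 M | 0.00160 M |  |
| zeta | 0.800 M | 0.00480 M |  |
| alpha | 1.20 M | 0.00160 M |  |
| eta | 0.480 M | 0.00160 M | 75 min |

| delta run: time / min | delta run: [target] / M | zeta run: time / min | zeta run: [target] / M | alpha run: time / min | alpha run: [target] / M |
|---|---|---|---|---|---|
| 2.7 | 0.001 | 2.7 | 0.017 | 2.7 | 0 |
| 8.2 | 0.008 | 8.2 | 0.063 | 8.2 | 0 |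
| 16 | 0.023 | 16 | 0.168 | 16 | 0.018 |
| 25 | 0.044 | 25 | 0.370 | 25 | 0.047 |
| 35 | 0.109 | 35 | 0.644 | 35 | 0.160 |
| 47 | 0.273 | 47 | 0.774 | 47 | 0.529 |
| 61 | 0.533 | 61 | 0.803 | 61 | 1.020 |
| 75 | 0.712 | 75 | 0.797 | 75 | 1.176 |

(readings scatter by 0.004 M)

* the power of [free catalyst] that the first rate follows, about the charge of the delta run; measure it at two percent of starting material made into target
* the power of [starting material] that the first rate follows, about the charge of the delta run; measure it at two percent of starting material made into target (one fixed amount of target, the same in the runs compared)
* target in the eta run at 75 min, as a share of the starting material charged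

- Overall: starting material -> target, with free catalyst as catalyst.
- Constant volume, constant temperature.
- The analysis sees a species whether free or bound.
- An order is taken over about fifteen percent of the charge, up and down.

Between 47 min and 61 min of the delta run, the ratio of target made to starting material left grows by a factor e every 10.4 min; we call this the growth time.

At 0.0160 M of target, the fed channel then gives 0.00151 M min⁻¹, while the delta readings around that amount show 0.00192 M min⁻¹, a fed share of 78.6%. The first zeta reading shows 0.00630 M min⁻¹. If the fed channel ignores catalyst, the remainder goes from 4.12 × 10⁻⁴ M min⁻¹ to 0.00479 M min⁻¹, a power of 2.23 in catalyst.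

The order of a sum is the share-weighted mean of its channels' powers, so we reckon ord_C at 0.478. In the alpha run the fed channel predicts 0.00227 M min⁻¹ against 0.00231 M min⁻¹, and the gap is smaller than the slope's scatter of 7.25 × 10⁻⁴ M min⁻¹. So we guess the remainder falls with power −2.23 in starting material, which puts ord_S at 0.307.

For the eta run the growth time stretches to 17.3 min and the remainder rises to 0.00129 M min⁻¹. The ratio at 75 min is therefore 3.55, which is 78.0% of the charge.

The forecast, holding that “product accelerates its own formation”, gives 0.8, 0.4 and 78%, its orders higher than ours. The flask gives 0.53, 0.27 and 77.7%.

    free catalyst + starting material ⇌ catalyst-substrate complex, settled at all times (0.3080 L mol⁻¹)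
    catalyst-substrate complex + free catalyst → target + 2 free catalyst (11340 L mol⁻¹ min⁻¹)
    catalyst-substrate complex + starting material ⇌ doubly bound catalyst, settled at all times (13.00 L mol⁻¹)
    starting material + target → 2 target (0.1134 L mol⁻¹ min⁻¹)

At two percent in the delta run, the doubly bound catalyst was the resting state, holding 66.5% of the catalyst charged, and the target-fed step gave 0.00142 M min⁻¹ of the 0.0019 M min⁻¹, more than the catalyst step. Later the delta run climbed from a quarter to half of its charge in 11.5 min, against 11.4 min from the growth time read off its readings, and the eta run reached 77.7% at 75 min, which is 4.34 of our estimated growth times of 17.3 min, or 4.08 of the 18.4 min that is one over the target-fed constant times 0.480 M.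

The data were generated by integration with made-up constants.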